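**Assumption (one line):** the target has no stereocentre and its diaryl ether bonds rotate freely, so it is one achiral compound and no stereocontrol is needed; rings are lettered A to H in the order of the SMILES string, and all 21 phenols are carried as methyl ethers.

## Retrosynthetic overview

1. Target ⇐ 21-fold O-demethylation of its permethyl ether; all eight benzene rings are bought, none is built, and only the seven diaryl ether C–O bonds are made.
2. Last bond: ring C oxygen to ring D carbon (Ullmann), joining the trimer phenol A–B–C with the pentamer bromide D–E–F–G–H.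
3. Pentamer ⇐ ring E carbon to ring F oxygen by a new light-driven copper decarboxylative aryloxylation of the D–E benzoic acid with the F–G–H phenol.
4. D–E acid ⇐ tetra-ortho ether by carboxylate-directed Ullmann coupling; F–G–H ⇐ H+G (Ullmann), Dakin, +F (Ullmann), Dakin.
5. A–B–C ⇐ B+C (Ullmann on an ortho-formyl bromide), +A (Ullmann), Dakin; order of joining: B–C, A–B, G–H, F–G, D–E, E–F, C–D.

## Route

Step 1
Reactants: 1 5-bromo-1,2,3-trimethoxybenzene
Product: 3 6-bromo-2,3,4-trimethoxybenzaldehyde, via alpha-chloro ether 2 (not isolated)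
Conditions: Cl2CHOMe, TiCl4, CH2Cl2, 0 °C; then H2O
Reagents that add atoms: dichloromethyl methyl ether, COC(Cl)Cl; water, O
Why: Rieche formylation; the two free ring positions are equivalent and activated ortho/para by methoxy groups, so one aldehyde results after hydrolysis of the alpha-chloro ether.

Step 2
Reactants: 4 4-bromo-2,6-dimethoxyphenol; 3 6-bromo-2,3,4-trimethoxybenzaldehyde
Product: 5 6-(4-bromo-2,6-dimethoxyphenoxy)-2,3,4-trimethoxybenzaldehyde
Conditions: CuI (10 mol%), picolinic acid (20 mol%), K3PO4, DMSO, 80 °C (1.2 equiv of 3)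
Reagents that add atoms: none
Why: Ullmann diaryl ether coupling in which the ortho-formyl-activated bromide of 3 reacts much faster than the electron-rich bromide para to the phenoxide oxygen of 4, so the B-ring bromide survives for the next step.

Step 3
Reactants: 5 6-(4-bromo-2,6-dimethoxyphenoxy)-2,3,4-trimethoxybenzaldehyde; 6 2,4,6-trimethoxyphenol
Product: 7 6-[2,6-dimethoxy-4-(2,4,6-trimethoxyphenoxy)phenoxy]-2,3,4-trimethoxybenzaldehyde
Conditions: CuI (10 mol%), picolinic acid (20 mol%), K3PO4, DMSO, 100 °C, Ar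
Reagents that add atoms: none
Why: Ullmann coupling of a di-ortho-substituted phenol with an unhindered aryl bromide, the combination the picolinic acid system handles well; the non-enolisable aldehyde is inert to the base.

Step 4
Reactants: 7 6-[2,6-dimethoxy-4-(2,4,6-trimethoxyphenoxy)phenoxy]-2,3,4-trimethoxybenzaldehyde
Product: 9 6-[2,6-dimethoxy-4-(2,4,6-trimethoxyphenoxy)phenoxy]-2,3,4-trimethoxyphenol, via aryl formate 8 (not isolated)
Conditions: mCPBA (1.2 equiv), CH2Cl2, 0 °C to rt; then K2CO3, MeOH, rt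
Reagents that add atoms: 3-chloroperbenzoic acid, OOC(=O)c1cccc(Cl)c1
Why: Dakin-type Baeyer–Villiger oxidation; the electron-rich aryl group with ortho and para oxygen donors migrates readily, the formate masks the phenol from the peracid, and methanolysis then frees it.

Step 5
Reactants: 10 3,4,5-trimethoxyphenol; 11 2-bromo-3,4,5-trimethoxybenzaldehyde
Product: 12 3,4,5-trimethoxy-2-(3,4,5-trimethoxyphenoxy)benzaldehyde
Conditions: CuI (10 mol%), picolinic acid (20 mol%), K3PO4, DMSO, 90 °C
Reagents that add atoms: none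
Why: Ullmann coupling of an unhindered phenol with a bromide activated by the ortho formyl group, which offsets the two flanking substituents.

Step 6
Reactants: 12 3,4,5-trimethoxy-2-(3,4,5-trimethoxyphenoxy)benzaldehyde
Product: 14 3,4,5-trimethoxy-2-(3,4,5-trimethoxyphenoxy)phenol, via aryl formate 13 (not isolated)
Conditions: mCPBA (1.2 equiv), CH2Cl2, 0 °C to rt; then K2CO3, MeOH, rt
Reagents that add atoms: 3-chloroperbenzoic acid, OOC(=O)c1cccc(Cl)c1
Why: Dakin-type Baeyer–Villiger oxidation, favoured by the para methoxy and ortho aryloxy groups of the migrating ring.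

Step 7
Reactants: 14 3,4,5-trimethoxy-2-(3,4,5-trimethoxyphenoxy)phenol; 15 3-bromo-4,5-dimethoxybenzaldehyde
Product: 16 3,4-dimethoxy-5-[3,4,5-trimethoxy-2-(3,4,5-trimethoxyphenoxy)phenoxy]benzaldehyde
Conditions: CuI (10 mol%), picolinic acid (20 mol%), K3PO4, DMSO, 100 °C
Reagents that add atoms: none
Why: Ullmann coupling with only one ortho substituent on each partner, and the formyl group makes the bromide slightly electron-poor.

Step 8
Reactants: 16 3,4-dimethoxy-5-[3,4,5-trimethoxy-2-(3,4,5-trimethoxyphenoxy)phenoxy]benzaldehyde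
Product: 18 3,4-dimethoxy-5-[3,4,5-trimethoxy-2-(3,4,5-trimethoxyphenoxy)phenoxy]phenol, via aryl formate 17 (not isolated)
Conditions: mCPBA (1.2 equiv), CH2Cl2, 0 °C to rt; then K2CO3, MeOH, rt
Reagents that add atoms: 3-chloroperbenzoic acid, OOC(=O)c1cccc(Cl)c1
Why: Dakin-type Baeyer–Villiger oxidation of a veratraldehyde-type ring, where the para methoxy group drives aryl migration.

Step 9
Reactants: 4 4-bromo-2,6-dimethoxyphenol; 19 2-bromo-3,4,5-trimethoxybenzoic acid
Product: 20 2-(4-bromo-2,6-dimethoxyphenoxy)-3,4,5-trimethoxybenzoic acid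
Conditions: CuI (10 mol%), K2CO3, DMF, 110 °C, no added ligand; acidic work-up
Reagents that add atoms: none
Why: Ullmann condensation with the ortho-carboxylate effect (Hurtley-type); the copper carboxylate delivers the metal to the neighbouring C–Br bond, which allows the tetra-ortho ether to form and leaves the unactivated D-ring bromide untouched under ligand-free conditions.

Step 10
Reactants: 20 2-(4-bromo-2,6-dimethoxyphenoxy)-3,4,5-trimethoxybenzoic acid; 18 3,4-dimethoxy-5-[3,4,5-trimethoxy-2-(3,4,5-trimethoxyphenoxy)phenoxy]phenol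
Product: 21 5-bromo-1,3-dimethoxy-2-{2,3,4-trimethoxy-6-[3,4-dimethoxy-5-(3,4,5-trimethoxy-2-(3,4,5-trimethoxyphenoxy)phenoxy)phenoxy]phenoxy}benzene
Conditions: Cu(OTf)2 (2.5 equiv), 2,6-lutidine (4 equiv), 3 Å MS, MeCN, 390 nm LEDs, 25 °C, Ar (1.5 equiv of 20; 18 added last)
Reagents that add atoms: none
Why: Proposed new method: photochemical decarboxylative aryloxylation, in which the divalent copper carboxylate of 20 undergoes ligand-to-metal charge transfer at 390 nm to give monovalent copper and an aroyloxyl radical whose loss of CO2 is accelerated by the ortho aryloxy group; the aryl radical (Pschorr-type cyclisation onto ring D is blocked because both ortho positions there carry OMe) is trapped by a second lutidine-ligated divalent copper centre bearing the phenoxide of 18, and the resulting aryl(aryloxy) trivalent copper species reductively eliminates the E–O–F bond as in Chan–Lam and Ullmann etherification; the closest known reaction type is the copper-LMCT decarboxylative hydroxylation and halogenation of benzoic acids, where the same copper-captured aryl radical couples with a carboxylate or halide instead of a phenoxide, and the lutidine-buffered, acetate-free copper source is chosen because phenols survive stoichiometric divalent copper with pyridine bases at room temperature in Chan–Lam couplings.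

Step 11
Reactants: 9 6-[2,6-dimethoxy-4-(2,4,6-trimethoxyphenoxy)phenoxy]-2,3,4-trimethoxyphenol; 21 5-bromo-1,3-dimethoxy-2-{2,3,4-trimethoxy-6-[3,4-dimethoxy-5-(3,4,5-trimethoxy-2-(3,4,5-trimethoxyphenoxy)phenoxy)phenoxy]phenoxy}benzene
Product: 22 henicosa-O-methyl ether of the target (all 21 hydroxyl groups as OMe)
Conditions: CuI (20 mol%), picolinic acid (40 mol%), K3PO4, DMSO, 110 °C, Ar (1.2 equiv of 9)
Reagents that add atoms: none
Why: Ullmann coupling of a hindered phenol with the only aryl bromide present, which sits between two ring hydrogens and is therefore the least hindered electrophilic site of the whole route.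

Step 12
Reactants: 22 henicosa-O-methyl ether of the target
Product: 24 CNP0309601.0 (target), via per-O-dibromoboryl ether 23 (not isolated)
Conditions: BBr3 (excess, about 3 equiv per OMe), CH2Cl2, −78 °C to rt, Ar; then H2O, 0 °C; Sephadex LH-20 under Ar
Reagents that add atoms: none
Why: Lewis-acid O-demethylation, in which bromide attacks the methyl group of each boron-complexed aryl methyl ether while diaryl ether bonds, which have no alkyl carbon to attack, stay intact; the boron-bound phenoxides are hydrolysed on quench.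

## Compound list

1 | 5-bromo-1,2,3-trimethoxybenzene | COc1cc(Br)cc(OC)c1OC | starting material
2 | 5-bromo-4-[chloro(methoxy)methyl]-1,2,3-trimethoxybenzene (racemic, transient) | COC(Cl)c1c(Br)cc(OC)c(OC)c1OC | intermediate (not isolated)
3 | 6-bromo-2,3,4-trimethoxybenzaldehyde (ring C unit) | O=Cc1c(Br)cc(OC)c(OC)c1OC | intermediate
4 | 4-bromo-2,6-dimethoxyphenol (ring B and ring D unit) | COc1cc(Br)cc(OC)c1O | starting material
5 | 6-(4-bromo-2,6-dimethoxyphenoxy)-2,3,4-trimethoxybenzaldehyde | O=Cc1c(Oc2c(OC)cc(Br)cc2OC)cc(OC)c(OC)c1OC | intermediate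
6 | 2,4,6-trimethoxyphenol (ring A unit) | COc1cc(OC)c(O)c(OC)c1 | starting material
7 | 6-[2,6-dimethoxy-4-(2,4,6-trimethoxyphenoxy)phenoxy]-2,3,4-trimethoxybenzaldehyde | O=Cc1c(Oc2c(OC)cc(Oc3c(OC)cc(OC)cc3OC)cc2OC)cc(OC)c(OC)c1OC | intermediate
8 | 6-[2,6-dimethoxy-4-(2,4,6-trimethoxyphenoxy)phenoxy]-2,3,4-trimethoxyphenyl formate | O=COc1c(Oc2c(OC)cc(Oc3c(OC)cc(OC)cc3OC)cc2OC)cc(OC)c(OC)c1OC | intermediate (not isolated)
9 | 6-[2,6-dimethoxy-4-(2,4,6-trimethoxyphenoxy)phenoxy]-2,3,4-trimethoxyphenol (trimer A–B–C) | Oc1c(Oc2c(OC)cc(Oc3c(OC)cc(OC)cc3OC)cc2OC)cc(OC)c(OC)c1OC | intermediate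
10 | 3,4,5-trimethoxyphenol (ring H unit) | COc1cc(O)cc(OC)c1OC | starting material
11 | 2-bromo-3,4,5-trimethoxybenzaldehyde (ring G unit) | O=Cc1cc(OC)c(OC)c(OC)c1Br | starting material
12 | 3,4,5-trimethoxy-2-(3,4,5-trimethoxyphenoxy)benzaldehyde | O=Cc1cc(OC)c(OC)c(OC)c1Oc1cc(OC)c(OC)c(OC)c1 | intermediate
13 | 3,4,5-trimethoxy-2-(3,4,5-trimethoxyphenoxy)phenyl formate | O=COc1cc(OC)c(OC)c(OC)c1Oc1cc(OC)c(OC)c(OC)c1 | intermediate (not isolated)
14 | 3,4,5-trimethoxy-2-(3,4,5-trimethoxyphenoxy)phenol | Oc1cc(OC)c(OC)c(OC)c1Oc1cc(OC)c(OC)c(OC)c1 | intermediate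
15 | 3-bromo-4,5-dimethoxybenzaldehyde (ring F unit) | O=Cc1cc(Br)c(OC)c(OC)c1 | starting material
16 | 3,4-dimethoxy-5-[3,4,5-trimethoxy-2-(3,4,5-trimethoxyphenoxy)phenoxy]benzaldehyde | O=Cc1cc(OC)c(OC)c(Oc2cc(OC)c(OC)c(OC)c2Oc2cc(OC)c(OC)c(OC)c2)c1 | intermediate
17 | 3,4-dimethoxy-5-[3,4,5-trimethoxy-2-(3,4,5-trimethoxyphenoxy)phenoxy]phenyl formate | O=COc1cc(OC)c(OC)c(Oc2cc(OC)c(OC)c(OC)c2Oc2cc(OC)c(OC)c(OC)c2)c1 | intermediate (not isolated)
18 | 3,4-dimethoxy-5-[3,4,5-trimethoxy-2-(3,4,5-trimethoxyphenoxy)phenoxy]phenol (trimer F–G–H) | Oc1cc(OC)c(OC)c(Oc2cc(OC)c(OC)c(OC)c2Oc2cc(OC)c(OC)c(OC)c2)c1 | intermediate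
19 | 2-bromo-3,4,5-trimethoxybenzoic acid (ring E unit) | OC(=O)c1cc(OC)c(OC)c(OC)c1Br | starting material
20 | 2-(4-bromo-2,6-dimethoxyphenoxy)-3,4,5-trimethoxybenzoic acid (dimer D–E) | OC(=O)c1cc(OC)c(OC)c(OC)c1Oc1c(OC)cc(Br)cc1OC | intermediate
21 | 5-bromo-1,3-dimethoxy-2-{2,3,4-trimethoxy-6-[3,4-dimethoxy-5-(3,4,5-trimethoxy-2-(3,4,5-trimethoxyphenoxy)phenoxy)phenoxy]phenoxy}benzene (pentamer D–E–F–G–H) | COc1cc(Br)cc(OC)c1Oc1c(OC)c(OC)c(OC)cc1Oc1cc(OC)c(OC)c(Oc2cc(OC)c(OC)c(OC)c2Oc2cc(OC)c(OC)c(OC)c2)c1 | intermediate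
22 | henicosa-O-methyl ether of the target (octamer A–H, 21 OMe) | COc1cc(OC)c(Oc2cc(OC)c(Oc3cc(OC)c(OC)c(OC)c3Oc3cc(OC)c(Oc4c(Oc5cc(OC)c(OC)c(Oc6cc(OC)c(OC)c(OC)c6Oc6cc(OC)c(OC)c(OC)c6)c5)cc(OC)c(OC)c4OC)c(OC)c3)c(OC)c2)c(OC)c1 | intermediate
23 | per-O-dibromoboryl ether of the target (each of the 21 phenol oxygens drawn as O–BBr2; idealised, vicinal oxygens may share one boron) | BrB(Br)Oc1cc(OB(Br)Br)c(Oc2cc(OB(Br)Br)c(Oc3cc(OB(Br)Br)c(OB(Br)Br)c(OB(Br)Br)c3Oc3cc(OB(Br)Br)c(Oc4c(Oc5cc(OB(Br)Br)c(OB(Br)Br)c(Oc6cc(OB(Br)Br)c(OB(Br)Br)c(OB(Br)Br)c6Oc6cc(OB(Br)Br)c(OB(Br)Br)c(OB(Br)Br)c6)c5)cc(OB(Br)Br)c(OB(Br)Br)c4OB(Br)Br)c(OB(Br)Br)c3)c(OB(Br)Br)c2)c(OB(Br)Br)c1 | intermediate (not isolated)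
24 | CNP0309601.0 (octameric phlorotannin, achiral) | Oc1cc(O)c(Oc2cc(O)c(Oc3cc(O)c(O)c(O)c3Oc3cc(O)c(Oc4c(Oc5cc(O)c(O)c(Oc6cc(O)c(O)c(O)c6Oc6cc(O)c(O)c(O)c6)c5)cc(O)c(O)c4O)c(O)c3)c(O)c2)c(O)c1 | target

## Step count and risk

Total step count: 12. Longest linear sequence: 7 steps (5, 6, 7, 8, 10, 11, 12).

**Step 10 (the proposed new decarboxylative aryloxylation).** The main risks are oxidation of the electron-rich phenol 18 by divalent copper and hydrogen abstraction by the aryl radical before copper capture. The fallback sets out from 20 and comes back at 21, using known chemistry only. Copper-LMCT iododecarboxylation ([Cu(MeCN)4]BF4 20 mol%, N-iodosuccinimide, 1-fluoro-2,4,6-trimethylpyridinium tetrafluoroborate, MeCN, 365 nm) gives 5-bromo-2-(6-iodo-2,3,4-trimethoxyphenoxy)-1,3-dimethoxybenzene F1. An iodide-selective Ullmann coupling of F1 with 18 (CuI, picolinic acid, K3PO4, DMSO, 80 °C) then forms the E–O–F bond and leaves the D-ring bromide in place, giving 21.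

**Step 9 (tetra-ortho ether).** Even with carboxylate assistance the coupling may stall, or the bromo acid may be reduced or decarboxylated. The fallback sets out from 4 and comes back at 20, replacing copper coupling by metal-free ligand coupling at trivalent iodine. Commercial methyl 3,4,5-trimethoxybenzoate F2 is iodinated next to the ester (N-iodosuccinimide, CF3CO2H, MeCN) to methyl 2-iodo-3,4,5-trimethoxybenzoate F3. One-pot oxidation and arene ligation (mCPBA, TsOH·H2O, MeCN; then 1,3,5-trimethoxybenzene) gives [2-(methoxycarbonyl)-3,4,5-trimethoxyphenyl](2,4,6-trimethoxyphenyl)iodonium tosylate F4. The potassium phenoxide of 4 (t-BuOK, THF, 0 to 40 °C) is arylated by F4, the ester-bearing aryl group transferring in preference to the more electron-rich trimethoxyphenyl group, to give methyl 2-(4-bromo-2,6-dimethoxyphenoxy)-3,4,5-trimethoxybenzoate F5. Saponification (LiOH, THF/H2O) returns 20.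

**Step 12 (21-fold demethylation).** Incomplete cleavage and loss of the air-sensitive polyphenol on isolation are the likely failures. The fallback sets out from 22 and comes back at 24, changing both the cleavage mechanism and the isolation. Hard-acid/soft-nucleophile cleavage (AlCl3, EtSH, CH2Cl2, 0 °C to rt) is followed by acetylation of the crude product in the same flask (Ac2O, pyridine, DMAP) to the henicosaacetate of the target F6. F6 is stable, can be purified on silica, and any partly methylated material can be separated and resubmitted. Acid methanolysis (AcCl cat., MeOH, 40 °C, Ar) then releases 24 without exposing phenoxides to air.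

## Further compounds

F1 | step 10 | 5-bromo-2-(6-iodo-2,3,4-trimethoxyphenoxy)-1,3-dimethoxybenzene | COc1cc(Br)cc(OC)c1Oc1c(OC)c(OC)c(OC)cc1I
F2 | step 9 | methyl 3,4,5-trimethoxybenzoate (bought) | COC(=O)c1cc(OC)c(OC)c(OC)c1
F3 | step 9 | methyl 2-iodo-3,4,5-trimethoxybenzoate | COC(=O)c1cc(OC)c(OC)c(OC)c1I
F4 | step 9 | [2-(methoxycarbonyl)-3,4,5-trimethoxyphenyl](2,4,6-trimethoxyphenyl)iodonium tosylate | COC(=O)c1cc(OC)c(OC)c(OC)c1[I+]c1c(OC)cc(OC)cc1OC.Cc1ccc(cc1)S(=O)(=O)[O-]
F5 | step 9 | methyl 2-(4-bromo-2,6-dimethoxyphenoxy)-3,4,5-trimethoxybenzoate | COC(=O)c1cc(OC)c(OC)c(OC)c1Oc1c(OC)cc(Br)cc1OC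
F6 | step 12 | henicosaacetate of the target (all 21 hydroxyl groups as OAc) | CC(=O)Oc1cc(OC(C)=O)c(Oc2cc(OC(C)=O)c(Oc3cc(OC(C)=O)c(OC(C)=O)c(OC(C)=O)c3Oc3cc(OC(C)=O)c(Oc4c(Oc5cc(OC(C)=O)c(OC(C)=O)c(Oc6cc(OC(C)=O)c(OC(C)=O)c(OC(C)=O)c6Oc6cc(OC(C)=O)c(OC(C)=O)c(OC(C)=O)c6)c5)cc(OC(C)=O)c(OC(C)=O)c4OC(C)=O)c(OC(C)=O)c3)c(OC(C)=O)c2)c(OC(C)=O)c1
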